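The runs cannot show a chain length: they give the monomer in chains, not the number of chains. The count is therefore a guess, namely one chain per initiator, so the average length n is the plateau of monomer in chains divided by the loading of 1 mol%. In each run the readings stay level from the first to the last, so the chains are taken to end early, and the plateau to hold until 80 min.

| setting | teal | ochre | grey | maple | cedar |
|---|---|---|---|---|---|
| free monomer | 1.3 M | 1.3 M | 1.3 M | 1.3 M | 1.3 M |
| transfer agent | 0.040 M | 0.079 M | 0.14 M | 0.0390 M | 0.150 M |
| initiator | 1 mol% | 1 mol% | 1 mol% | 1 mol% | 1 mol% |
| remark | run made earlier | run made earlier | run made earlier |  |  |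
| time |  |  |  | 80 min | 80 min |

| run | time / min | monomer in chains / % |
|---|---|---|
| teal | 8.00 | 10.0 |
| teal | 15.0 | 11.0 |
| teal | 25.0 | 8.8 |
| teal | 30.0 | 10.3 |
| teal | 40.0 | 10.3 |
| ochre | 8.00 | 5.6 |
| ochre | 15.0 | 5.7 |
| ochre | 25.0 | 5.4 |
| ochre | 30.0 | 6.3 |
| ochre | 40.0 | 6.2 |
| grey | 4.00 | 3.5 |
| grey | 10.0 | 3.5 |
| grey | 20.0 | 4.2 |
| grey | 30.0 | 3.7 |
| grey | 40.0 | 4.6 |

(standard deviation of a reading: 0.5 percentage points)

* which of the two ends with the longer chains by the average number of monomer units in a chain (chains begun, living or dead) ("neither" if they lie within 10 %) (maple / cedar / neither)
* average number of monomer units in a chain (chains begun, living or dead) at the end, maple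
* average number of monomer units in a chain (chains begun, living or dead) at the end, cedar

- the average divides the monomer in chains by the number of chains begun, living and dead together
- the numbers in the tables scatter by 0.5 percentage points (one standard deviation)
- the earlier runs do not show the number of chains; that part of a forecast is a guess

As a rough reckoning, free monomer [M] and transfer agent [T] are frozen at their charges, although both fall while the chains grow, so the ratio at the start stands for the ratio during growth. The first unit enters at initiation, and the others follow at a rate set against stopping:

n = 1 + C·[M]/[T]

C is the growth-to-stop ratio, the units added per stop at equal concentrations, and the inverse of the usual chain-transfer constant. The plateau means give these readings: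

teal 0.279, ochre 0.294, grey 0.312

Their mean is C = 0.295.

The bound from below takes teal's C, the lowest reading, with the agent at its charge. The bound from above takes grey's C, the highest reading, with the agent lowered by the whole initiator charge, 0.0130 M, at one agent per chain.

maple: 10.3 to 16.6
cedar: 3.42 to 3.96

C was read with the agent at its charge, so the same convention gives the tightest figures: 10.8 for maple and 3.56 for cedar. Maple's bracket lies above cedar's.

The forecast named maple, with 10.3 and 3.7, on the view that “the agent seems to kill them without starting new ones”.

The simulation gives maple, with 10.6 for maple and 3.44 for cedar, the latter at the lower edge of its bracket.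

    free monomer + initiator → living end + monomer in chains (k = 0.0192 /M/s)
    free monomer + living end → monomer in chains + living end, rate k2*[living end]*[free monomer] (k = 0.0650 /M/s)
    living end + transfer agent → dead chain (kL = 0.221 /M/s)
    monomer in chains → over-reaction product (k = 1.45 × 10⁻⁶ /s)
    free monomer → uncatalysed product (k = 7.87 × 10⁻⁴ /s)

In cedar, the step building chains has half its turnover behind it by 0.988 min, and the step to uncatalysed product only by 14.2 min, much later. At 80.0 min cedar holds 3.44 % monomer in chains beside 94.3 % uncatalysed product.

A neighbour of cedar with 0.78 M of free monomer and the agent still at 0.150 M gets 2.53 from C; the computed length is 2.41.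

(The data were computed on assumed constants, noise included.)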